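**Retrosynthetic overview**

1. The target is the C2-symmetric (3R,3'R) dimer. Global deprotection comes last, and the two dihydropyran rings are closed together, late, by O1–C2 etherification of a phenol/primary-alcohol pair.
2. C3 is set on an open chain by catalyst-controlled hydroboration of a 1,1-disubstituted alkene whose substituents are the B-ring aryl group and the ring-A CH2.
3. Key disconnection: both C4–C4a bonds. C4 is a benzylic CH2 on C4a, and C4a is ortho to the O1-bearing C8a of resorcinol ring A. A 2-arylallyl aryl ether delivers its terminal alkene carbon to exactly this position and releases O1 as a phenol, so a two-directional aromatic Claisen rearrangement builds both C2–C3–C4–C4a chains at once.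
4. The bis(allyl aryl ether) comes from a double Suzuki–Miyaura coupling of a core diaryl-ether dichloride with an α-borylallyl ether made from resorcinol and propargyl bromide.
5. The core comes from an Ullmann diaryl ether synthesis followed by double ortho-lithiation/hydroxylation between OMe and OAr. Ring order: B rings (bought) → ring A attached by the Claisen step (no ring closed) → both pyran rings in step 10.

Key step: step 8

Remark: both C3 centres of the SMILES are read as R, so the target is the homochiral (3R,3'R) isomer.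
Remark: the antipode of the cobalt ligand in step 9 is to be chosen on a mono-alkene model so that hydride goes to the face giving 3R.

**Route**

Step 1
Reactants: 1 4-chloro-3-methoxyphenol; 2 4-bromo-1-chloro-2-methoxybenzene
Product: 3 4,4'-oxybis(1-chloro-2-methoxybenzene)
Conditions: CuI (10 mol%), N,N-dimethylglycine·HCl (30 mol%), Cs2CO3, dioxane, 100 °C
Reagents that add atoms: none
Why: Ullmann-type copper-catalysed diaryl ether coupling should occur at the C–Br bond only, since aryl chlorides are inert to Cu(I) under these conditions.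

Step 2
Reactants: 3 4,4'-oxybis(1-chloro-2-methoxybenzene)
Product: 6 6,6'-oxybis(3-chloro-2-methoxyphenol), via 2,2'-dilithiated diaryl ether 4 (not isolated), via bis(dimethyl boronate) 5 (not isolated)
Conditions: s-BuLi (2.5 equiv), TMEDA, THF, –78 °C; B(OMe)3, –78 °C → rt; AcOH, 30% H2O2, 0 °C → rt
Reagents that add atoms: hydrogen peroxide, OO (oxygen of each new OH); sec-butyllithium, [Li]C(C)CC, and trimethyl borate, COB(OC)OC, leave Li and B(OMe)2 only in intermediates 4 and 5
Why: Directed ortho-metalation should take place on each ring at the C–H flanked by OMe and the diaryl ether oxygen (cooperative 1,3-directing groups, as in the 2,2'-dilithiation of diphenyl ether), the C–Cl bonds do not exchange at –78 °C, and borylation followed by peroxide oxidation turns each C–Li into C–OH.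

Step 3
Reactants: 6 6,6'-oxybis(3-chloro-2-methoxyphenol)
Product: 7 1,1'-oxybis[2-(benzyloxy)-4-chloro-3-methoxybenzene]
Conditions: BnBr (2.5 equiv), K2CO3, DMF, 50 °C
Reagents that add atoms: benzyl bromide, BrCc1ccccc1
Why: Williamson etherification of the two hindered but acidic 2,6-dioxygenated phenols with a reactive benzylic halide in a dipolar aprotic solvent.

Step 4
Reactants: 8 resorcinol (3 equiv)
Product: 9 3-(triisopropylsilyloxy)phenol
Conditions: TIPSCl (1 equiv), imidazole, DMF, 0 °C → rt; excess resorcinol removed by aqueous wash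
Reagents that add atoms: chlorotriisopropylsilane, CC(C)[Si](Cl)(C(C)C)C(C)C
Why: Statistical monosilylation of a symmetrical diol with excess diol, the bulky silyl chloride reacting once.

Step 5
Reactants: 9 3-(triisopropylsilyloxy)phenol; 10 propargyl bromide
Product: 11 1-(prop-2-yn-1-yloxy)-3-(triisopropylsilyloxy)benzene
Conditions: K2CO3, acetone, 50 °C
Reagents that add atoms: none
Why: Williamson O-alkylation of the phenoxide with a propargylic halide under conditions that leave the aryl triisopropylsilyl ether intact.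

Step 6
Reactants: 11 1-(prop-2-yn-1-yloxy)-3-(triisopropylsilyloxy)benzene
Product: 12 4,4,5,5-tetramethyl-2-{3-[3-(triisopropylsilyloxy)phenoxy]prop-1-en-2-yl}-1,3,2-dioxaborolane
Conditions: B2pin2 (1.1 equiv), MeOH (2 equiv), N-aryl NHC–CuCl (SIMes·CuCl, 5 mol%), NaOtBu (5 mol%), THF, –50 °C → rt
Reagents that add atoms: bis(pinacolato)diboron, CC1(C)OB(OC1(C)C)B1OC(C)(C)C(C)(C)O1
Why: Copper-catalysed protoboration of a terminal alkyne; with an N-aryl carbene ligand and a propargylic oxygen substituent the Cu–B species should add with boron on the internal carbon, and methanol protonates the vinylcopper to give the 1,1-disubstituted vinylboronate.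

Step 7
Reactants: 7 1,1'-oxybis[2-(benzyloxy)-4-chloro-3-methoxybenzene]; 12 vinylboronate (2.5 equiv)
Product: 13 1,1'-oxybis{2-(benzyloxy)-3-methoxy-4-[3-(3-(triisopropylsilyloxy)phenoxy)prop-1-en-2-yl]benzene}
Conditions: Pd(OAc)2 (5 mol%), SPhos (10 mol%), K3PO4, toluene/H2O (10:1), 80 °C
Reagents that add atoms: none
Why: Double Suzuki–Miyaura coupling; the bulky electron-rich biarylphosphine should enable oxidative addition into the electron-rich ortho-methoxy aryl chlorides, and any Pd ionisation of the product allyl aryl ether is degenerate because the two termini of a 2-arylallyl unit are equivalent.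

Step 8
Reactants: 13 bis(2-arylallyl 3-silyloxyphenyl ether)
Product: 14 2,2'-{oxybis[(3-(benzyloxy)-2-methoxy-4,1-phenylene)(prop-1-ene-2,3-diyl)]}bis[5-(triisopropylsilyloxy)phenol] (each ring-A phenol carries at C2 the CH2 of a 2-arylallyl group)
Conditions: PhNEt2 (degassed), 190 °C, sealed tube, base-washed glassware
Reagents that add atoms: none
Why: On heating, each 2-arylallyl aryl ether unit should undergo a concerted suprafacial [3,3]-sigmatropic shift through a chair-like six-membered transition state, in which the O–CH2 bond breaks as the terminal =CH2 carbon bonds to the ring-A carbon ortho to the ether oxygen; the cyclohexadienone then tautomerises to the phenol, so both C4–C4a bonds form and both future O1 hydroxyls are unmasked in one operation. The closest known reaction type is the thermal aromatic Claisen rearrangement of 2-substituted allyl aryl ethers in a high-boiling amine. No ring is closed and no stereocentre is created; the central allyl carbon, which carries the B-ring aryl group, becomes the prochiral 1,1-disubstituted alkene carbon (future C3) and does not crowd the reacting termini. The selectivity needed is regioselectivity between the two ortho carbons of each 3-silyloxyphenyl ether: migration to the carbon between the two oxygens would create a 1,2,3-trisubstituted arene next to the bulky triisopropylsilyloxy group, and a meta donor electronically favours the ortho carbon para to it, so the distal carbon (future C4a) should be preferred at both ends. The basic solvent and acid-free glassware should suppress addition of the freed phenols to the electron-rich alkenes, and minor regioisomers are to be removed by chromatography.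

Step 9
Reactants: 14 bis[2-(2-arylallyl)phenol]
Product: 17 (2R,2'R)-2,2'-[oxybis(3-(benzyloxy)-2-methoxy-4,1-phenylene)]bis{3-[2-hydroxy-4-(triisopropylsilyloxy)phenyl]propan-1-ol}, via bis(trimethylsilyl ether) 15 (not isolated), via bis(pinacol alkylboronate) 16 (not isolated)
Conditions: BSA (3 equiv), THF, rt, volatiles removed in vacuo; chiral iminopyridine–oxazoline CoCl2 complex (5 mol% per alkene), NaBHEt3 (15 mol%), HBpin (2.5 equiv), THF, rt; NaBO3·4H2O, THF/H2O, rt
Reagents that add atoms: sodium perborate, [Na+].[Na+].O[B-]1(O)OO[B-](O)(O)OO1 (oxygen of each new CH2OH); pinacolborane, [H]B1OC(C)(C)C(C)(C)O1 (hydrogen at C3, boron only in 16); N,O-bis(trimethylsilyl)acetamide, CC(=N[Si](C)(C)C)O[Si](C)(C)C (silicon only in 15 and 16)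
Why: Cobalt-catalysed asymmetric anti-Markovnikov hydroboration of 1,1-disubstituted aryl alkenes: the chiral Co–H should deliver hydride to C3 on the face fixed by the ligand, which distinguishes the aryl from the CH2Ar substituent. Transient TMS capping keeps the phenolic O–H away from the hydride catalyst, and stereoretentive perborate oxidation also hydrolyses the aryl TMS ethers while the TIPS ethers remain. The two centres are set independently, so the minor facial pathway should end mostly in the meso diastereomer, which is to be separated here or at 18.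

Step 10
Reactants: 17 (R,R)-bis(phenol–primary alcohol)
Product: 18 (3R,3'R)-3,3'-[oxybis(3-(benzyloxy)-2-methoxy-4,1-phenylene)]bis[7-(triisopropylsilyloxy)chromane]
Conditions: PPh3, DIAD, THF (0.01 M), 0 °C → rt
Reagents that add atoms: none
Why: Double intramolecular Mitsunobu etherification (6-exo-tet attack of each ring-A phenoxide on the activated primary carbon) forms both O1–C2 bonds; C3 is not a reacting centre and keeps its configuration, and no other free phenol is present.

Step 11
Reactants: 18 bis(7-silyloxychromane)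
Product: 19 (3R,3'R)-3,3'-[oxybis(3-(benzyloxy)-2-methoxy-4,1-phenylene)]bis(chroman-7-ol)
Conditions: TBAF (2.4 equiv), AcOH (2.4 equiv), THF, 0 °C
Reagents that add atoms: none
Why: Fluoride-induced cleavage of the two aryl triisopropylsilyl ethers, buffered with acetic acid so that no free phenoxide is exposed to air or base.

Step 12
Reactants: 19 bis(benzyl ether)
Product: 20 (3R,3'R)-3,3'-[oxybis(3-hydroxy-2-methoxy-4,1-phenylene)]bis(chroman-7-ol) (CNP0116832.1)
Conditions: H2 (1 atm), 10% Pd/C, EtOAc/MeOH, rt
Reagents that add atoms: none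
Why: Catalytic hydrogenolysis should cleave only the two O–benzyl bonds; the diaryl ether, the chroman C–O bonds and the C3 benzylic C–H centres are inert, so the product needs only filtration.

**Compound list**

1 | 4-chloro-3-methoxyphenol | COc1cc(O)ccc1Cl | starting material
2 | 4-bromo-1-chloro-2-methoxybenzene | COc1cc(Br)ccc1Cl | starting material
3 | 4,4'-oxybis(1-chloro-2-methoxybenzene) | COc1cc(Oc2ccc(Cl)c(OC)c2)ccc1Cl | intermediate
4 | 2,2'-dilithiated diaryl ether (Li between OMe and OAr on each ring) | COc1c(Cl)ccc(Oc2ccc(Cl)c(OC)c2[Li])c1[Li] | intermediate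
5 | bis(dimethyl boronate) of 3 | COc1c(Cl)ccc(Oc2ccc(Cl)c(OC)c2B(OC)OC)c1B(OC)OC | intermediate
6 | 6,6'-oxybis(3-chloro-2-methoxyphenol) | COc1c(Cl)ccc(Oc2ccc(Cl)c(OC)c2O)c1O | intermediate
7 | 1,1'-oxybis[2-(benzyloxy)-4-chloro-3-methoxybenzene] | COc1c(Cl)ccc(Oc2ccc(Cl)c(OC)c2OCc2ccccc2)c1OCc1ccccc1 | intermediate
8 | resorcinol | Oc1cccc(O)c1 | starting material
9 | 3-(triisopropylsilyloxy)phenol | CC(C)[Si](Oc1cccc(O)c1)(C(C)C)C(C)C | intermediate
10 | propargyl bromide (3-bromoprop-1-yne) | BrCC#C | starting material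
11 | 1-(prop-2-yn-1-yloxy)-3-(triisopropylsilyloxy)benzene | C#CCOc1cccc(O[Si](C(C)C)(C(C)C)C(C)C)c1 | intermediate
12 | 4,4,5,5-tetramethyl-2-{3-[3-(triisopropylsilyloxy)phenoxy]prop-1-en-2-yl}-1,3,2-dioxaborolane | C=C(COc1cccc(O[Si](C(C)C)(C(C)C)C(C)C)c1)B1OC(C)(C)C(C)(C)O1 | intermediate
13 | 1,1'-oxybis{2-(benzyloxy)-3-methoxy-4-[3-(3-(triisopropylsilyloxy)phenoxy)prop-1-en-2-yl]benzene} | COc1c(C(=C)COc2cccc(O[Si](C(C)C)(C(C)C)C(C)C)c2)ccc(Oc2ccc(C(=C)COc3cccc(O[Si](C(C)C)(C(C)C)C(C)C)c3)c(OC)c2OCc2ccccc2)c1OCc1ccccc1 | intermediate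
14 | 2,2'-{oxybis[(3-(benzyloxy)-2-methoxy-4,1-phenylene)(prop-1-ene-2,3-diyl)]}bis[5-(triisopropylsilyloxy)phenol] | COc1c(C(=C)Cc2ccc(O[Si](C(C)C)(C(C)C)C(C)C)cc2O)ccc(Oc2ccc(C(=C)Cc3ccc(O[Si](C(C)C)(C(C)C)C(C)C)cc3O)c(OC)c2OCc2ccccc2)c1OCc1ccccc1 | intermediate
15 | bis(trimethylsilyl ether) of 14 | COc1c(C(=C)Cc2ccc(O[Si](C(C)C)(C(C)C)C(C)C)cc2O[Si](C)(C)C)ccc(Oc2ccc(C(=C)Cc3ccc(O[Si](C(C)C)(C(C)C)C(C)C)cc3O[Si](C)(C)C)c(OC)c2OCc2ccccc2)c1OCc1ccccc1 | intermediate
16 | (R,R)-bis(pinacol alkylboronate), TMS ethers in place | COc1c([C@@H](Cc2ccc(O[Si](C(C)C)(C(C)C)C(C)C)cc2O[Si](C)(C)C)CB2OC(C)(C)C(C)(C)O2)ccc(Oc2ccc([C@@H](Cc3ccc(O[Si](C(C)C)(C(C)C)C(C)C)cc3O[Si](C)(C)C)CB3OC(C)(C)C(C)(C)O3)c(OC)c2OCc2ccccc2)c1OCc1ccccc1 | intermediate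
17 | (2R,2'R)-2,2'-[oxybis(3-(benzyloxy)-2-methoxy-4,1-phenylene)]bis{3-[2-hydroxy-4-(triisopropylsilyloxy)phenyl]propan-1-ol} | COc1c([C@@H](Cc2ccc(O[Si](C(C)C)(C(C)C)C(C)C)cc2O)CO)ccc(Oc2ccc([C@@H](Cc3ccc(O[Si](C(C)C)(C(C)C)C(C)C)cc3O)CO)c(OC)c2OCc2ccccc2)c1OCc1ccccc1 | intermediate
18 | (3R,3'R)-3,3'-[oxybis(3-(benzyloxy)-2-methoxy-4,1-phenylene)]bis[7-(triisopropylsilyloxy)chromane] | COc1c([C@@H]2COc3cc(O[Si](C(C)C)(C(C)C)C(C)C)ccc3C2)ccc(Oc2ccc([C@@H]3COc4cc(O[Si](C(C)C)(C(C)C)C(C)C)ccc4C3)c(OC)c2OCc2ccccc2)c1OCc1ccccc1 | intermediate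
19 | (3R,3'R)-3,3'-[oxybis(3-(benzyloxy)-2-methoxy-4,1-phenylene)]bis(chroman-7-ol) | COc1c([C@@H]2COc3cc(O)ccc3C2)ccc(Oc2ccc([C@@H]3COc4cc(O)ccc4C3)c(OC)c2OCc2ccccc2)c1OCc1ccccc1 | intermediate
20 | (3R,3'R)-3,3'-[oxybis(3-hydroxy-2-methoxy-4,1-phenylene)]bis(chroman-7-ol) | COc1c([C@@H]2COc3cc(O)ccc3C2)ccc(Oc2ccc([C@@H]3COc4cc(O)ccc4C3)c(OC)c2O)c1O | target

**Step count**

Total steps: 12. Longest linear sequence: 9 steps (1 → 2 → 3 → 7 → 8 → 9 → 10 → 11 → 12; the resorcinol branch 4 → 5 → 6 → 7 → … → 12 is equally long).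

**Steps most likely to fail**

Step 8 (two-directional Claisen rearrangement). What may go wrong: one or both allyl termini migrate to the ring-A carbon between the two oxygens, so the bis-distal isomer is eroded statistically over two events; the liberated phenols may also add to the electron-rich 1,1-disubstituted alkenes at high temperature. Fallback, setting out from 13 and returning at 14: the two C4–C4a bonds would be made by palladium-catalysed allyl–aryl cross-coupling instead of a sigmatropic shift. 4-Bromoresorcinol would be monosilylated at the less hindered hydroxyl para to bromine (TIPSCl, imidazole) to give 2-bromo-5-(triisopropylsilyloxy)phenol F1. Miyaura borylation (B2pin2, PdCl2(dppf), KOAc, dioxane) would then give 5-(triisopropylsilyloxy)-2-(4,4,5,5-tetramethyl-1,3,2-dioxaborolan-2-yl)phenol F2. Pd(0) with a bisphosphine would ionise each allyl aryl ether of 13, with the 3-silyloxyphenoxide as leaving group, to a 2-aryl-π-allyl complex whose two termini are equivalent. Suzuki-type coupling with F2 would place the CH2 on the boron-bearing carbon (ortho to OH, para to OTIPS), giving 14 with the ring-A regiochemistry fixed by the reagent.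

Step 9 (asymmetric hydroboration). What may go wrong: poor facial discrimination between the ortho-methoxyaryl and arylmethyl substituents at one or both alkenes, or cobalt-hydride-mediated migration of the alkene into conjugation before borylation. Fallback, setting out from 14 (as its bis-TMS ether 15) and returning at 17: C3 would be set by dynamic kinetic resolution instead of alkene face selection. Uncatalysed hydroboration of 15 with 9-BBN would give the bis(B-alkyl-9-borabicyclononane) adduct F3 and, after NaBO3, the diol F4 as a mixture of all stereoisomers. TPAP/NMO would oxidise each primary alcohol through the lactol to the bis(3-arylchroman-2-one) F5. The α-aryl lactone centre epimerises readily with base, so iridium-catalysed asymmetric hydrogenation of racemic α-substituted lactones to diols (chiral spiro P,N,N ligand, H2, KOtBu, short contact to spare the silyl ethers) should funnel the whole mixture to 17.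

Step 7 (double Suzuki–Miyaura coupling). What may go wrong: sluggish oxidative addition at the second electron-rich aryl chloride, protodeboronation of the α-substituted vinylboronate, or palladium ionisation of the allyl aryl ether followed by capture by hydroxide. Fallback, setting out from 7 and 9 and returning at 13: the polarity of the coupling would be reversed so that the sensitive allyl ether meets palladium only under mild conditions. Miyaura borylation of 7 (B2pin2, Pd/XPhos, KOAc, dioxane) would give 2,2'-[oxybis(3-(benzyloxy)-2-methoxy-4,1-phenylene)]bis(4,4,5,5-tetramethyl-1,3,2-dioxaborolane) F6. Alkylation of 9 with 2,3-dibromopropene (K2CO3, acetone) would give 1-[(2-bromoprop-2-en-1-yl)oxy]-3-(triisopropylsilyloxy)benzene F7. Coupling of F6 with F7 (PdCl2(dppf), K2CO3, dioxane/H2O, 60 °C) proceeds by fast oxidative addition at the vinyl bromide and would give 13.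

**Further compounds**

F1 | step 8 | 2-bromo-5-(triisopropylsilyloxy)phenol | CC(C)[Si](Oc1ccc(Br)c(O)c1)(C(C)C)C(C)C
F2 | step 8 | 5-(triisopropylsilyloxy)-2-(4,4,5,5-tetramethyl-1,3,2-dioxaborolan-2-yl)phenol | CC(C)[Si](Oc1ccc(B2OC(C)(C)C(C)(C)O2)c(O)c1)(C(C)C)C(C)C
F3 | step 9 | bis(B-alkyl-9-borabicyclo[3.3.1]nonane) adduct of 15, stereoisomer mixture | COc1c(C(Cc2ccc(O[Si](C(C)C)(C(C)C)C(C)C)cc2O[Si](C)(C)C)CB2C3CCCC2CCC3)ccc(Oc2ccc(C(Cc3ccc(O[Si](C(C)C)(C(C)C)C(C)C)cc3O[Si](C)(C)C)CB3C4CCCC3CCC4)c(OC)c2OCc2ccccc2)c1OCc1ccccc1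
F4 | step 9 | 2,2'-[oxybis(3-(benzyloxy)-2-methoxy-4,1-phenylene)]bis{3-[2-hydroxy-4-(triisopropylsilyloxy)phenyl]propan-1-ol}, stereoisomer mixture | COc1c(C(Cc2ccc(O[Si](C(C)C)(C(C)C)C(C)C)cc2O)CO)ccc(Oc2ccc(C(Cc3ccc(O[Si](C(C)C)(C(C)C)C(C)C)cc3O)CO)c(OC)c2OCc2ccccc2)c1OCc1ccccc1
F5 | step 9 | 3,3'-[oxybis(3-(benzyloxy)-2-methoxy-4,1-phenylene)]bis[7-(triisopropylsilyloxy)chroman-2-one], stereoisomer mixture | COc1c(C2Cc3ccc(O[Si](C(C)C)(C(C)C)C(C)C)cc3OC2=O)ccc(Oc2ccc(C3Cc4ccc(O[Si](C(C)C)(C(C)C)C(C)C)cc4OC3=O)c(OC)c2OCc2ccccc2)c1OCc1ccccc1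
F6 | step 7 | 2,2'-[oxybis(3-(benzyloxy)-2-methoxy-4,1-phenylene)]bis(4,4,5,5-tetramethyl-1,3,2-dioxaborolane) | COc1c(B2OC(C)(C)C(C)(C)O2)ccc(Oc2ccc(B3OC(C)(C)C(C)(C)O3)c(OC)c2OCc2ccccc2)c1OCc1ccccc1
F7 | step 7 | 1-[(2-bromoprop-2-en-1-yl)oxy]-3-(triisopropylsilyloxy)benzene | C=C(Br)COc1cccc(O[Si](C(C)C)(C(C)C)C(C)C)c1
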